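**Retrosynthetic overview**

1. The target comes from acetonide removal of a protected 3-acyl-4-hydroxy-dihydropyranone, whose tricarbonyl core is the product of a 1,3-O→C acyl shift of a C4 enol ester of the side-chain acid.
2. Key disconnection: the C4–C5 bond of the dihydropyranone ring (O1–C2(=O)–C3–C4–C5–C6), made as C4=C5 by ring-closing metathesis of an acyclic enol ester diene. Enabling feature: C4 is an oxygen-bearing enol carbon next to the unsubstituted C5H2 and 1,3 to the acyl-bearing C3, and C6 is a secondary carbinol carbon; so C4 can come from a CH2=C(O-acyl) unit, C5 from the vinyl group of (R)-but-3-en-2-ol, and the O-acyl group can then migrate to C3.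
3. The metathesis precursor is assembled from three pieces: (R)-but-3-en-2-ol (O1, C6, C5), but-3-ynoic acid (C2, C3, C4) and the side-chain acid, which is added across the alkyne.
4. The side-chain acid comes from E-selective cross-metathesis of (R)-4-methylhept-6-enoic acid (from (R)-citronellal) with a vinyl-dioxane (from (S)-2-methylbutan-1-ol by Sharpless epoxidation and C2-selective vinyl-cuprate opening).
5. Ring order: temporary 1,3-dioxane (acetonide) first, dihydropyranone last; the acetonide is removed in the final step.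

Key step: step 12

Remark on the chemistry: the acyl-dihydropyranone is one tautomeric tricarbonyl system and is written throughout as the 4-hydroxy enol drawn for the target.

**Route**

Step 1
Reactants: 1 (S)-2-methylbutan-1-ol
Product: 3 ethyl (2E,4S)-4-methylhex-2-enoate, via (S)-2-methylbutanal 2 (not isolated)
Conditions: TEMPO (1 mol%), KBr, NaOCl, CH2Cl2/aq. NaHCO3, 0 °C; organic layer dried (MgSO4); then Ph3P=CHCO2Et, CH2Cl2, 0 to 23 °C
Reagents that add atoms: ethyl (triphenylphosphoranylidene)acetate CCOC(=O)C=P(c1ccccc1)(c1ccccc1)c1ccccc1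
Why: Anelli (TEMPO/hypochlorite) oxidation followed directly by Wittig olefination with the stabilised ylide should give the E-enoate without isolating the volatile, epimerisable aldehyde; the stereocentre is taken from the chiral pool.

Step 2
Reactants: 3 ethyl (2E,4S)-4-methylhex-2-enoate
Product: 4 (2E,4S)-4-methylhex-2-en-1-ol
Conditions: i-Bu2AlH (2.2 equiv), CH2Cl2, −78 °C; aqueous potassium sodium tartrate work-up
Reagents that add atoms: none
Why: 1,2-Reduction of an α,β-unsaturated ester to the allylic alcohol with i-Bu2AlH is routine and leaves the alkene geometry and the stereocentre untouched.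

Step 3
Reactants: 4 (2E,4S)-4-methylhex-2-en-1-ol
Product: 5 [(2R,3R)-3-[(2S)-butan-2-yl]oxiran-2-yl]methanol
Conditions: Ti(OiPr)4 (10 mol%), D-(−)-diethyl tartrate (12 mol%), t-BuOOH, 4 Å MS, CH2Cl2, −20 °C
Reagents that add atoms: tert-butyl hydroperoxide CC(C)(C)OO
Why: Sharpless asymmetric epoxidation of an E-allylic alcohol, in which the D-(−)-tartrate ligand should direct oxygen to the face giving the (2R,3R)-epoxide under reagent control, overriding the adjacent methyl-bearing centre.

Step 4
Reactants: 5 [(2R,3R)-3-[(2S)-butan-2-yl]oxiran-2-yl]methanol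
Product: 6 (2S,3R,4S)-2-ethenyl-4-methylhexane-1,3-diol
Conditions: CH2=CHMgBr (4 equiv), CuI (15 mol%), THF/Et2O, −40 to −10 °C; aq. NH4Cl, then NaIO4 wash
Reagents that add atoms: vinylmagnesium bromide C=C[Mg]Br
Why: Copper-catalysed Grignard opening of a 2,3-epoxy alcohol should occur by SN2 attack at C2, because C3 is shielded by the sec-butyl branch; inversion at C2 sets the vinyl-bearing centre and the C3 carbinol is retained, and periodate removes any 1,2-diol regioisomer.

Step 5
Reactants: 6 (2S,3R,4S)-2-ethenyl-4-methylhexane-1,3-diol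
Product: 7 (4R,5S)-4-[(2S)-butan-2-yl]-5-ethenyl-2,2-dimethyl-1,3-dioxane
Conditions: 2,2-dimethoxypropane, PPTS (5 mol%), CH2Cl2, 23 °C
Reagents that add atoms: 2,2-dimethoxypropane COC(C)(C)OC
Why: Acid-catalysed transketalisation of a 1,3-diol to its acetonide is reliable and masks both hydroxyls through the metathesis and acyl-transfer steps.

Step 6
Reactants: 8 (R)-citronellal
Product: 9 (4R)-4,8-dimethylnona-1,7-diene
Conditions: Ph3PCH3Br, KOtBu, THF, 0 to 23 °C
Reagents that add atoms: methyltriphenylphosphonium bromide C[P+](c1ccccc1)(c1ccccc1)c1ccccc1.[Br-]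
Why: Wittig methylenation of an aliphatic aldehyde; the stereocentre is β to the carbonyl and cannot epimerise.

Step 7
Reactants: 9 (4R)-4,8-dimethylnona-1,7-diene
Product: 10 (4R)-4-methylhept-6-enal
Conditions: O3 (1.0 equiv, Sudan red 7B end-point), pyridine (cat.), CH2Cl2/MeOH, −78 °C; then Me2S, −78 to 23 °C
Reagents that add atoms: ozone [O-][O+]=O
Why: Chemoselective ozonolysis, in which the electron-rich trisubstituted alkene should react with electrophilic ozone well before the monosubstituted vinyl group, and reductive work-up gives the aldehyde.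

Step 8
Reactants: 10 (4R)-4-methylhept-6-enal
Product: 11 (4R)-4-methylhept-6-enoic acid
Conditions: NaClO2, NaH2PO4, 2-methylbut-2-ene, t-BuOH/H2O, 0 to 23 °C
Reagents that add atoms: sodium chlorite [Na+].[O-]Cl=O
Why: Pinnick oxidation converts the aldehyde into the acid without touching the terminal alkene, the scavenger removing the hypochlorous acid formed.

Step 9
Reactants: 7 (4R,5S)-4-[(2S)-butan-2-yl]-5-ethenyl-2,2-dimethyl-1,3-dioxane; 11 (4R)-4-methylhept-6-enoic acid
Product: 12 (4R,6E)-7-[(4R,5S)-4-[(2S)-butan-2-yl]-2,2-dimethyl-1,3-dioxan-5-yl]-4-methylhept-6-enoic acid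
Conditions: second-generation Hoveyda–Grubbs catalyst (5 mol%), 11 (2.5 equiv), CH2Cl2, 40 °C
Reagents that add atoms: none
Why: Olefin cross-metathesis between the unhindered terminal alkene of 11 and the α-branched vinyl group of 7, which is slow to homodimerise, should give the E-alkene preferentially under thermodynamic control; the free acid is tolerated by the ruthenium carbene.

Step 10
Reactants: 13 (R)-but-3-en-2-ol; 14 but-3-ynoic acid
Product: 15 (2R)-but-3-en-2-yl but-3-ynoate
Conditions: DCC (1.1 equiv), DMAP (2 mol%), CH2Cl2, −20 to 0 °C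
Reagents that add atoms: none
Why: Steglich esterification at low temperature with minimal DMAP acylates the secondary alcohol with retention, since its C–O bond is not touched, and should keep the β,γ-alkyne from isomerising to the allenoate.

Step 11
Reactants: 12 (4R,6E)-7-[(4R,5S)-4-[(2S)-butan-2-yl]-2,2-dimethyl-1,3-dioxan-5-yl]-4-methylhept-6-enoic acid; 15 (2R)-but-3-en-2-yl but-3-ynoate
Product: 16 (2R)-but-3-en-2-yl 3-{[(4R,6E)-7-[(4R,5S)-4-[(2S)-butan-2-yl]-2,2-dimethyl-1,3-dioxan-5-yl]-4-methylhept-6-enoyl]oxy}but-3-enoate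
Conditions: Ph3PAuNTf2 (3 mol%), 15 (1.5 equiv), toluene, 40 °C
Reagents that add atoms: none
Why: Markovnikov hydro-acyloxylation of a terminal alkyne by a carboxylic acid under monovalent gold catalysis should give the 1,1-disubstituted enol ester regioselectively under neutral conditions that spare the acetonide, the internal alkene and the allylic ester.

Step 12
Reactants: 16 (2R)-but-3-en-2-yl 3-{[(4R,6E)-7-[(4R,5S)-4-[(2S)-butan-2-yl]-2,2-dimethyl-1,3-dioxan-5-yl]-4-methylhept-6-enoyl]oxy}but-3-enoate
Product: 19 (6R)-3-{(4R,6E)-7-[(4R,5S)-4-[(2S)-butan-2-yl]-2,2-dimethyl-1,3-dioxan-5-yl]-4-methylhept-6-enoyl}-4-hydroxy-6-methyl-5,6-dihydro-2H-pyran-2-one, via 3,6-dihydropyranone enol ester 17 (not isolated), via 5,6-dihydropyranone enol ester 18 (not isolated)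
Conditions: second-generation Hoveyda–Grubbs catalyst (10 mol%), 1,4-benzoquinone (10 mol%), toluene (0.005 M), 70 °C; then DBU (1.5 equiv), DMAP (0.3 equiv), 0 to 23 °C; aq. citric acid work-up
Reagents that add atoms: none
Why: Proposed new method: ring-closing metathesis onto an enol ester as the 1,1-disubstituted partner is not established, but it is the direct analogue of the known ring-closing metathesis of 2-alkoxy- and 2-silyloxy-1,ω-dienes (enol ether and silyl enol ether partners) with second-generation ruthenium carbenes: the carbene loads on the monosubstituted allylic-ester alkene, adds [2+2] to the CH2=C(O-acyl) unit with ruthenium on the CH2 carbon, and cycloreversion releases Ru=CH2 and the ring C4=C5 bond, so no Fischer carbene arises. The only ring, the six-membered lactone, is closed in this event by metathesis between the carbon that becomes C5 and the enol-ester carbon C4, with loss of ethene. DBU then shifts C4=C5 into conjugation (C3=C4), the usual base isomerisation of 3,6-dihydro- to 5,6-dihydropyran-2-ones, and DMAP moves the acyl group from the C4 oxygen to C3 through the acylpyridinium/β-keto-lactone enolate pair, the known Fries-type 1,3-O→C shift of 4-acyloxy-5,6-dihydropyranones, driven by the hydrogen-bonded tricarbonyl enol. No stereocentre is formed: C6 is carried unchanged from (R)-but-3-en-2-ol because neither its C–O nor its C–H bond is broken, and the side-chain centres are remote. The step needs the two terminal alkenes to react in preference to the internal E-alkene and needs the unconjugated enol ester to survive until ring closure; the first is secured by the fast six-membered closure at high dilution against a 1,2-disubstituted alkene flanked by the dioxane, the second by benzoquinone, which suppresses Ru–H alkene migration until the base is added.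

Step 13
Reactants: 19 (6R)-3-{(4R,6E)-7-[(4R,5S)-4-[(2S)-butan-2-yl]-2,2-dimethyl-1,3-dioxan-5-yl]-4-methylhept-6-enoyl}-4-hydroxy-6-methyl-5,6-dihydro-2H-pyran-2-one
Product: 20 (6R)-4-hydroxy-3-[(4R,6E,8S,9R,10S)-9-hydroxy-8-(hydroxymethyl)-4,10-dimethyldodec-6-enoyl]-6-methyl-5,6-dihydro-2H-pyran-2-one
Conditions: AcOH/THF/H2O (3:1:1), 40 °C
Reagents that add atoms: none
Why: Acid-catalysed hydrolysis of the isopropylidene acetal frees the 1,3-diol; the acyl-dihydropyranone enol and the E-alkene should be stable to dilute acetic acid and no stereocentre is touched.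

**Compound list**

1 | (S)-2-methylbutan-1-ol | CC[C@H](C)CO | starting material
2 | (S)-2-methylbutanal | CC[C@H](C)C=O | intermediate (not isolated)
3 | ethyl (2E,4S)-4-methylhex-2-enoate | CC[C@H](C)/C=C/C(=O)OCC | intermediate
4 | (2E,4S)-4-methylhex-2-en-1-ol | CC[C@H](C)/C=C/CO | intermediate
5 | [(2R,3R)-3-[(2S)-butan-2-yl]oxiran-2-yl]methanol | CC[C@H](C)[C@H]1O[C@@H]1CO | intermediate
6 | (2S,3R,4S)-2-ethenyl-4-methylhexane-1,3-diol | CC[C@H](C)[C@@H](O)[C@@H](C=C)CO | intermediate
7 | (4R,5S)-4-[(2S)-butan-2-yl]-5-ethenyl-2,2-dimethyl-1,3-dioxane | CC[C@H](C)[C@@H](OC1(C)C)[C@@H](C=C)CO1 | intermediate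
8 | (R)-citronellal, (3R)-3,7-dimethyloct-6-enal | O=CC[C@H](C)CCC=C(C)C | starting material
9 | (4R)-4,8-dimethylnona-1,7-diene | C=CC[C@H](C)CCC=C(C)C | intermediate
10 | (4R)-4-methylhept-6-enal | C=CC[C@H](C)CCC=O | intermediate
11 | (4R)-4-methylhept-6-enoic acid | C=CC[C@H](C)CCC(=O)O | intermediate
12 | (4R,6E)-7-[(4R,5S)-4-[(2S)-butan-2-yl]-2,2-dimethyl-1,3-dioxan-5-yl]-4-methylhept-6-enoic acid | CC[C@H](C)[C@@H](OC1(C)C)[C@@H](/C=C/C[C@H](C)CCC(=O)O)CO1 | intermediate
13 | (R)-but-3-en-2-ol | C=C[C@@H](C)O | starting material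
14 | but-3-ynoic acid | C#CCC(=O)O | starting material
15 | (2R)-but-3-en-2-yl but-3-ynoate | C#CCC(=O)O[C@H](C)C=C | intermediate
16 | (2R)-but-3-en-2-yl 3-{[(4R,6E)-7-[(4R,5S)-4-[(2S)-butan-2-yl]-2,2-dimethyl-1,3-dioxan-5-yl]-4-methylhept-6-enoyl]oxy}but-3-enoate | CC[C@H](C)[C@@H](OC1(C)C)[C@@H](/C=C/C[C@H](C)CCC(=O)OC(=C)CC(=O)O[C@H](C)C=C)CO1 | intermediate
17 | (6R)-6-methyl-2-oxo-3,6-dihydro-2H-pyran-4-yl ester of acid 12 (β,γ-unsaturated lactone, C4=C5) | CC[C@H](C)[C@@H](OC2(C)C)[C@@H](/C=C/C[C@H](C)CCC(=O)OC1=C[C@@H](C)OC(=O)C1)CO2 | intermediate (not isolated)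
18 | (6R)-6-methyl-2-oxo-5,6-dihydro-2H-pyran-4-yl ester of acid 12 (conjugated lactone, C3=C4) | CC[C@H](C)[C@@H](OC2(C)C)[C@@H](/C=C/C[C@H](C)CCC(=O)OC1=CC(=O)O[C@H](C)C1)CO2 | intermediate (not isolated)
19 | (6R)-3-{(4R,6E)-7-[(4R,5S)-4-[(2S)-butan-2-yl]-2,2-dimethyl-1,3-dioxan-5-yl]-4-methylhept-6-enoyl}-4-hydroxy-6-methyl-5,6-dihydro-2H-pyran-2-one | CC[C@H](C)[C@@H](OC2(C)C)[C@@H](/C=C/C[C@H](C)CCC(=O)C1=C(O)C[C@@H](C)OC1=O)CO2 | intermediate
20 | (6R)-4-hydroxy-3-[(4R,6E,8S,9R,10S)-9-hydroxy-8-(hydroxymethyl)-4,10-dimethyldodec-6-enoyl]-6-methyl-5,6-dihydro-2H-pyran-2-one | CC[C@H](C)[C@@H](O)[C@@H](/C=C/C[C@H](C)CCC(=O)C1=C(O)C[C@@H](C)OC1=O)CO | target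

**Step count and risk**

Total steps: 13. Longest linear sequence: 9 steps (steps 1–5, 9, 11, 12, 13).

Steps most likely to fail:

1. Step 12 (proposed new method). The enol-ester alkene may engage the ruthenium carbene too slowly, so that catalyst decay, migration of the terminal alkenes or intermolecular metathesis with the side-chain alkene takes over; in the second stage, base-induced E1cB opening of the lactone could compete with acyl transfer. Fallback, with known chemistry only (vinylboronate ring-closing metathesis, oxidation, then acylation with in situ 1,3-acyl shift), setting out from 15 and 12 and coming back at 19: Et3N isomerises 15 to the allenoate (2R)-but-3-en-2-yl buta-2,3-dienoate F1. Copper-catalysed β-borylation (CuCl, Xantphos, NaOtBu, B2pin2, MeOH) gives the alkenylboronate (2R)-but-3-en-2-yl 3-(4,4,5,5-tetramethyl-1,3,2-dioxaborolan-2-yl)but-3-enoate F2. Ring-closing metathesis with the second-generation Grubbs catalyst still closes the ring through C4=C5 and gives the cyclic alkenylboronate (6R)-6-methyl-4-(4,4,5,5-tetramethyl-1,3,2-dioxaborolan-2-yl)-3,6-dihydro-2H-pyran-2-one F3. NaBO3·4H2O oxidation gives (6R)-4-hydroxy-6-methyl-5,6-dihydro-2H-pyran-2-one F4. DCC/DMAP coupling of F4 with acid 12 gives the O-acyl compound 18, which rearranges under the same conditions to 19.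

2. Step 11. The β,γ-alkynoate may isomerise to the allenoate, the cationic gold catalyst may strip the acetonide, or the addition may stall at near-equimolar stoichiometry. Fallback, in which the C4–O bond is made by oxidative copper coupling instead of alkyne addition, setting out from 15 and coming back at 16: 15 is isomerised to the allenoate (2R)-but-3-en-2-yl buta-2,3-dienoate F1 and borylated to the alkenylboronate (2R)-but-3-en-2-yl 3-(4,4,5,5-tetramethyl-1,3,2-dioxaborolan-2-yl)but-3-enoate F2 as in the fallback above. KHF2 converts F2 into potassium trifluoro{4-[(2R)-but-3-en-2-yloxy]-4-oxobut-1-en-2-yl}borate F5. Cu(OAc)2-catalysed coupling of F5 with acid 12 (DMAP, 4 Å MS, O2, CH2Cl2) gives enol ester 16.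

3. Step 9. Homodimerisation of 11 may outpace the cross event, E-selectivity may erode, or secondary metathesis may scramble the product. Fallback, Julia–Kocienski olefination instead of metathesis, setting out from 7 and 11 and coming back at 12: ozonolysis of 7 with NaBH4 work-up gives [(4R,5S)-4-[(2S)-butan-2-yl]-2,2-dimethyl-1,3-dioxan-5-yl]methanol F6. Mitsunobu reaction with 1-phenyl-1H-tetrazole-5-thiol gives the sulfide 5-({[(4R,5S)-4-[(2S)-butan-2-yl]-2,2-dimethyl-1,3-dioxan-5-yl]methyl}sulfanyl)-1-phenyl-1H-tetrazole F7, and (NH4)6Mo7O24/H2O2 oxidation gives the sulfone 5-({[(4R,5S)-4-[(2S)-butan-2-yl]-2,2-dimethyl-1,3-dioxan-5-yl]methyl}sulfonyl)-1-phenyl-1H-tetrazole F8. Acid 11 is esterified (TMSCHN2) to methyl (4R)-4-methylhept-6-enoate F9 and ozonised (Me2S work-up) to methyl (4R)-4-methyl-6-oxohexanoate F10. Coupling of F8 with F10 (KN(SiMe3)2, DME, −60 °C) should give the E-configured methyl (4R,6E)-7-[(4R,5S)-4-[(2S)-butan-2-yl]-2,2-dimethyl-1,3-dioxan-5-yl]-4-methylhept-6-enoate F11, and LiOH hydrolysis returns acid 12.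

Further compounds
F1 | step 12 | (2R)-but-3-en-2-yl buta-2,3-dienoate | C=C=CC(=O)O[C@H](C)C=C
F2 | step 12 | (2R)-but-3-en-2-yl 3-(4,4,5,5-tetramethyl-1,3,2-dioxaborolan-2-yl)but-3-enoate | C=C(CC(=O)O[C@H](C)C=C)B1OC(C)(C)C(C)(C)O1
F3 | step 12 | (6R)-6-methyl-4-(4,4,5,5-tetramethyl-1,3,2-dioxaborolan-2-yl)-3,6-dihydro-2H-pyran-2-one | C[C@@H]1C=C(CC(=O)O1)B1OC(C)(C)C(C)(C)O1
F4 | step 12 | (6R)-4-hydroxy-6-methyl-5,6-dihydro-2H-pyran-2-one | C[C@@H]1CC(O)=CC(=O)O1
F5 | step 11 | potassium trifluoro{4-[(2R)-but-3-en-2-yloxy]-4-oxobut-1-en-2-yl}borate | [K+].C=C(CC(=O)O[C@H](C)C=C)[B-](F)(F)F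
F6 | step 9 | [(4R,5S)-4-[(2S)-butan-2-yl]-2,2-dimethyl-1,3-dioxan-5-yl]methanol | CC[C@H](C)[C@@H](OC1(C)C)[C@@H](CO)CO1
F7 | step 9 | 5-({[(4R,5S)-4-[(2S)-butan-2-yl]-2,2-dimethyl-1,3-dioxan-5-yl]methyl}sulfanyl)-1-phenyl-1H-tetrazole | CC[C@H](C)[C@@H](OC1(C)C)[C@@H](CSc2nnnn2-c2ccccc2)CO1
F8 | step 9 | 5-({[(4R,5S)-4-[(2S)-butan-2-yl]-2,2-dimethyl-1,3-dioxan-5-yl]methyl}sulfonyl)-1-phenyl-1H-tetrazole | CC[C@H](C)[C@@H](OC1(C)C)[C@@H](CS(=O)(=O)c2nnnn2-c2ccccc2)CO1
F9 | step 9 | methyl (4R)-4-methylhept-6-enoate | C=CC[C@H](C)CCC(=O)OC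
F10 | step 9 | methyl (4R)-4-methyl-6-oxohexanoate | O=CC[C@H](C)CCC(=O)OC
F11 | step 9 | methyl (4R,6E)-7-[(4R,5S)-4-[(2S)-butan-2-yl]-2,2-dimethyl-1,3-dioxan-5-yl]-4-methylhept-6-enoate | CC[C@H](C)[C@@H](OC1(C)C)[C@@H](/C=C/C[C@H](C)CCC(=O)OC)CO1
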